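Locants follow benzofuran numbering (O1, C2, C3, C3a, C4–C7, C7a); ring A is the benzo ring and ring B is the 4-hydroxy-3,5-dimethoxyphenyl ring.
Cuts: with both OH groups masked as silyl ethers, the dihydrofuran ring is cut at O1–C2 and then at C3a–C3. This leaves two C6–C3 phenols: methyl dihydroferulate (ring A) and (E)-sinapyl alcohol (ring B with C2=C3).
Enabling feature: C2 is benzylic to ring B and para to its oxygen O4' (donor). O1 sits on C7a next to C3a (acceptor once ring A is a dienone). A spiro cyclopropane C3a–C3–C2 on a dearomatised ring A must therefore move C2 from C3a to O1 and give the ring O1–C2–C3–C3a–C7a.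
Forward order: ring A is raised to the C3a-diazo/C7a-oxo level (nitration, reduction, diazotisation) and sinapyl alcohol is bis-silylated. A chiral dirhodium carbene transfer joins the halves: the cyclopropane forms first, then the dihydrofuran ring as ring A re-aromatises and the helper N2 is lost. Desilylation ends the route.
Stereochemistry: C3 comes from catalyst-controlled face selection on the E-alkene when C3a–C3 forms. C2 follows from C3 in the trans-selective O1–C2 closure, and the spiro centre is temporary.

Key step: step 5

Assumption: the facial sense of Rh2(TCPTTL)4 on this new pair of partners cannot be derived safely from precedent, so the route is written for the catalyst enantiomer (from D- or L-tert-leucine) that delivers the (2S,3R) series; the first run shows which one this is. (TBS = tert-butyldimethylsilyl.)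

Step 1
Reactants: 1 methyl 3-(4-hydroxy-3-methoxyphenyl)propanoate (methyl dihydroferulate)
Product: 2 methyl 3-(4-hydroxy-3-methoxy-5-nitrophenyl)propanoate
Conditions: HNO3 (65%, 1.05 equiv), AcOH, 5–10 °C
Reagents that add atoms: nitric acid, O[N+](=O)[O-]
Why: Electrophilic aromatic nitration directed by the free phenol, whose para position and one ortho position are blocked, should take the remaining ortho carbon (the later C3a), as is usual for vanillin and 4-alkylguaiacols.

Step 2
Reactants: 2 methyl 3-(4-hydroxy-3-methoxy-5-nitrophenyl)propanoate
Product: 3 methyl 3-(3-amino-4-hydroxy-5-methoxyphenyl)propanoate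
Conditions: H2 (1 atm), 10% Pd/C, MeOH, rt
Reagents that add atoms: none
Why: Catalytic hydrogenation of a nitroarene to the aniline leaves the ester and the aryl ethers untouched, and the air-sensitive aminophenol is carried on at once.

Step 3
Reactants: 3 methyl 3-(3-amino-4-hydroxy-5-methoxyphenyl)propanoate
Product: 4 methyl 3-(3-diazo-5-methoxy-4-oxocyclohexa-1,5-dien-1-yl)propanoate (ortho-quinone diazide of ring A)
Conditions: t-BuONO (1.2 equiv), TFA (5 mol %), CH2Cl2, 0 °C, dark; cold aq NaHCO3 wash; kept cold and in solution
Reagents that add atoms: tert-butyl nitrite, CC(C)(C)ON=O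
Why: Diazotisation of an ortho-aminophenol gives a diazonium ion whose strongly acidic OH loses its proton, which is the classical entry to neutral ortho-quinone diazides (diazo oxides).

Step 4
Reactants: 5 (E)-sinapyl alcohol, 4-[(E)-3-hydroxyprop-1-enyl]-2,6-dimethoxyphenol
Product: 6 (E)-sinapyl alcohol bis-TBS ether, tert-butyl{4-[(E)-3-(tert-butyldimethylsilyloxy)prop-1-enyl]-2,6-dimethoxyphenoxy}dimethylsilane
Conditions: TBSCl (2.4 equiv), imidazole (5 equiv), DMF, rt
Reagents that add atoms: tert-butyldimethylsilyl chloride, CC(C)(C)[Si](C)(C)Cl
Why: Standard imidazole-promoted silylation caps both OH groups, which blocks O–H insertion in the next step and keeps ring B a π-donor; the alkene geometry is untouched.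

Step 5
Reactants: 4 methyl 3-(3-diazo-5-methoxy-4-oxocyclohexa-1,5-dien-1-yl)propanoate; 6 (E)-sinapyl alcohol bis-TBS ether
Product: 8 methyl 3-[(2S,3R)-2-(4-tert-butyldimethylsilyloxy-3,5-dimethoxyphenyl)-3-(tert-butyldimethylsilyloxymethyl)-7-methoxy-2,3-dihydrobenzofuran-5-yl]propanoate, via spirocyclopropyl dienone 7 (not isolated)
Conditions: Rh2(TCPTTL)4 (dirhodium tetrakis[N-tetrachlorophthaloyl-tert-leucinate], 1 mol %, using the enantiomer that gives (2S,3R)-8), 6 (1.0 equiv), 4 (1.5 equiv, syringe pump over 4 h), 4 Å MS, PhCF3, 25–40 °C, dark
Reagents that add atoms: none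
Why: Proposed new method: Rh2(TCPTTL)4, a dimer of divalent rhodium, should expel N2 from 4 to give an electrophilic quinoid carbene at C3a, which the E-alkene of 6 attacks through C3 because the positive charge that builds at C2 is carried by the 4-silyloxy-3,5-dimethoxyphenyl ring B, and collapse closes the three-membered ring C3a–C3–C2 of 7 by a stereospecific [2+1] addition. In 7 the C3a–C2 bond lies between the donor ring B and the dienone acceptor, so it should ionise at once with release of ring strain and gain of ring A aromaticity, and the phenolate O1 then closes the five-membered ring on C2 of the quinoid benzylic cation in a 5-exo-trig mode, overall a Cloke–Wilson-type 1,3-shift of C2 from C3a to O1. The closest known reaction types are the dirhodium-catalysed formal [3+2] cycloadditions of cyclic 2-diazo-1,3-diketones and of diazonaphthoquinones with styrenes and enol ethers and the enantioselective spirocyclopropanation of styrenes with quinone diazides; new here are the benzenoid ortho-quinone diazide, the 1,2-disubstituted cinnamyl-type alkene and the enantioselective course of the whole cascade. C3 is fixed when C3a–C3 forms, by the chiral carboxylate pocket that admits one face of the alkene, and is not touched afterwards, whereas the spiro centre C3a is erased on aromatisation. C2 is controlled by C3, since O1 enters on the side that C3a leaves (least motion, retention of the trans cyclopropane geometry) and a fully free cation would also close anti to the CH2OTBS group, so both paths should lead to the 2,3-trans ring. The step needs addition to the alkene rather than insertion into the allylic C–H bonds, ylide formation at oxygen, attack on ring B or carbene dimerisation, which the electron-rich styrene π bond, the bulky silyl groups on both oxygens, the flat tied-back carbene and the slow addition of 4 should secure.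

Step 6
Reactants: 8 methyl 3-[(2S,3R)-2-(4-tert-butyldimethylsilyloxy-3,5-dimethoxyphenyl)-3-(tert-butyldimethylsilyloxymethyl)-7-methoxy-2,3-dihydrobenzofuran-5-yl]propanoate
Product: 9 methyl 3-[(2S,3R)-2-(4-hydroxy-3,5-dimethoxyphenyl)-3-(hydroxymethyl)-7-methoxy-2,3-dihydrobenzofuran-5-yl]propanoate (target)
Conditions: Et3N·3HF (6 equiv), THF, rt
Reagents that add atoms: none
Why: Fluoride-induced silyl ether cleavage under buffered, slightly acidic conditions frees both hydroxyl groups without ester hydrolysis and without forming the ring B phenoxide that could reopen O1–C2 through the para-quinone methide, so C2 and C3 stay as set.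

Compound list
1 | methyl 3-(4-hydroxy-3-methoxyphenyl)propanoate (methyl dihydroferulate) | COC(=O)CCc1ccc(O)c(OC)c1 | starting material
2 | methyl 3-(4-hydroxy-3-methoxy-5-nitrophenyl)propanoate | COC(=O)CCc1cc(OC)c(O)c(c1)[N+](=O)[O-] | intermediate
3 | methyl 3-(3-amino-4-hydroxy-5-methoxyphenyl)propanoate | COC(=O)CCc1cc(N)c(O)c(OC)c1 | intermediate
4 | methyl 3-(3-diazo-5-methoxy-4-oxocyclohexa-1,5-dien-1-yl)propanoate | COC(=O)CCC1=CC(=[N+]=[N-])C(=O)C(OC)=C1 | intermediate
5 | (E)-sinapyl alcohol | COc1cc(/C=C/CO)cc(OC)c1O | starting material
6 | (E)-sinapyl alcohol bis-TBS ether | COc1cc(/C=C/CO[Si](C)(C)C(C)(C)C)cc(OC)c1O[Si](C)(C)C(C)(C)C | intermediate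
7 | methyl 3-[(1S,2R,3S)-1-(4-TBSO-3,5-dimethoxyphenyl)-2-(TBSOCH2)-5-methoxy-4-oxospiro[2.5]octa-5,7-dien-7-yl]propanoate; aryl and CH2OTBS trans on the cyclopropane, ring carbonyl on the face of CH2OTBS; not isolated | COC(=O)CCC1=C[C@@]2(C(=O)C(OC)=C1)[C@H](CO[Si](C)(C)C(C)(C)C)[C@H]2c1cc(OC)c(O[Si](C)(C)C(C)(C)C)c(OC)c1 | intermediate
8 | methyl 3-[(2S,3R)-2-(4-TBSO-3,5-dimethoxyphenyl)-3-(TBSOCH2)-7-methoxy-2,3-dihydrobenzofuran-5-yl]propanoate (2,3-trans) | COC(=O)CCc1cc(OC)c2c(c1)[C@H](CO[Si](C)(C)C(C)(C)C)[C@@H](c1cc(OC)c(O[Si](C)(C)C(C)(C)C)c(OC)c1)O2 | intermediate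
9 | methyl 3-[(2S,3R)-2-(4-hydroxy-3,5-dimethoxyphenyl)-3-(hydroxymethyl)-7-methoxy-2,3-dihydrobenzofuran-5-yl]propanoate (2,3-trans) | COC(=O)CCc1cc(OC)c2c(c1)[C@H](CO)[C@@H](c1cc(OC)c(O)c(OC)c1)O2 | target

Total steps: 6. Longest linear sequence: 5 (steps 1, 2, 3, 5, 6).

Steps most likely to fail

1. Step 5 (the labelled step).
- Process at risk: carbene transfer to a 1,2-disubstituted alkene may be slow. Carbene dimerisation, insertion into the allylic C–H bonds next to the silyloxy group or poor facial selectivity could then take over.
- Fallback (known chemistry: oxidative phenol coupling followed by resolution): it sets out from 1 and 5 and comes back at 9. 5 is added slowly to an excess of 1 and Ag2O in acetone–CH2Cl2 at rt. The two phenoxyl radicals should couple between the β-carbon of 5 and the free ortho carbon of 1. Tautomerisation restores the ring A phenol and gives the para-quinone methide methyl 3-{4-hydroxy-3-[1-hydroxy-3-(3,5-dimethoxy-4-oxocyclohexa-2,5-dien-1-ylidene)propan-2-yl]-5-methoxyphenyl}propanoate F1. This closes the same O1–C2 bond anti to CH2OH. The racemic trans product is separated on a chiral stationary phase into 9 and the (2R,3S) enantiomer of 9 F2, which is set aside.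

2. Step 3.
- Process at risk: loss of N2, light-induced Wolff ring contraction, and azo coupling of the diazonium ion with unreacted electron-rich 3, during formation, concentration or storage of the neutral diazo oxide.
- Fallback: it sets out from 3 and comes back at 4. 3 is diazotised with t-BuONO and HBF4·OEt2 in Et2O–MeCN at −10 °C. The acid medium protonates the remaining amine, and the salt 2-hydroxy-3-methoxy-5-(3-methoxy-3-oxopropyl)benzenediazonium tetrafluoroborate F3 precipitates and can be filtered and stored cold. Just before step 5 it is shaken with cold aqueous NaHCO3 and PhCF3. The dried organic layer, which holds 4, goes straight into the syringe pump, so 4 is never handled neat.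

3. Step 1.
- Process at risk: oxidation of the electron-rich guaiacol ring to quinones, ipso attack at the carbon that bears the side chain, and nitration para to the methoxy group.
- Fallback: it sets out from 1 and comes back at 3, so 2 is bypassed. 1 is coupled at pH 9 (Na2CO3 buffer, 0 °C) with diazotised sulfanilic acid. This electrophile is too weak to oxidise the ring and attacks only ortho to the phenoxide. It gives the azo dye methyl 3-{4-hydroxy-3-methoxy-5-[(E)-(4-sulfophenyl)diazenyl]phenyl}propanoate F4. Reductive cleavage of the N=N bond with Na2S2O4 in aqueous MeOH should give 3, and the water-soluble amine fragment is washed out.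

Further compounds
F1 | step 5 | methyl 3-{4-hydroxy-3-[1-hydroxy-3-(3,5-dimethoxy-4-oxocyclohexa-2,5-dien-1-ylidene)propan-2-yl]-5-methoxyphenyl}propanoate (racemic para-quinone methide, not isolated) | COC(=O)CCc1cc(OC)c(O)c(c1)C(CO)C=C1C=C(OC)C(=O)C(OC)=C1
F2 | step 5 | methyl 3-[(2R,3S)-2-(4-hydroxy-3,5-dimethoxyphenyl)-3-(hydroxymethyl)-7-methoxy-2,3-dihydrobenzofuran-5-yl]propanoate (enantiomer of 9) | COC(=O)CCc1cc(OC)c2c(c1)[C@@H](CO)[C@H](c1cc(OC)c(O)c(OC)c1)O2
F3 | step 3 | 2-hydroxy-3-methoxy-5-(3-methoxy-3-oxopropyl)benzenediazonium tetrafluoroborate | COC(=O)CCc1cc(OC)c(O)c([N+]#N)c1.F[B-](F)(F)F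
F4 | step 1 | methyl 3-{4-hydroxy-3-methoxy-5-[(E)-(4-sulfophenyl)diazenyl]phenyl}propanoate | COC(=O)CCc1cc(OC)c(O)c(/N=N/c2ccc(cc2)S(=O)(=O)O)c1
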